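**Retrosynthetic overview**

1. The hydroperoxide is unmasked last from peroxyketal 35. The (2Z,4E)-diene comes from a Stille union of Z-iodoalkene 30 with peroxy-stannane 34. The C-1 carbinol/CH2OAc pair of the cyclopentane is traced back to an exocyclic methylene (osmylation), and that to the cyclopentenyl-methanol 25 (reductive 1,3-transposition).
2. Key disconnection: the bond between C-1 of the 5-methyl-2-oxocyclopent-3-enyl ring and C-2 of the cyclopentane, made by an ester-dianion Carroll ([3,3]) rearrangement of cyclopent-2-enyl β-keto ester 20 with loss of CO2.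
3. Enabling feature: the enone-ring carbon is α to its ring ketone and can carry a CO2 tether. Cyclopentane C-2 lies next to the oxygenated quaternary C-1, which can be traced back to an sp2 carbon, so C-2, C-1 and C-5 form an allyl unit with the ester oxygen on C-5 (six-atom array Cα=C(O)–O–C-5–C-1=C-2).
4. Fragments: keto ester 19 from (R)-pulegone (its methyl stereocentre becomes C-5 of the enone ring); alcohol 15 by Evans syn-aldol and ring-closing metathesis, with a temporary oxasilacycle that fixes the Z-alkene and is opened by iododesilylation.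
5. Ring order: cyclopentanone ring (Favorskii contraction, step 12) and cyclopentene ring (metathesis, step 5) before the coupling; temporary oxasiline ring made in step 10 and destroyed in step 11; enone unsaturation after the key step (step 16).

Key step: step 15

Remark: metal enolates, boron aldolates, ozonides and catalyst-bound species are treated as reactive forms of reagents or substrates and are not numbered.

Step 1
Reactants: 1 (4S)-4-benzyl-1,3-oxazolidin-2-one; 2 pent-4-enoyl chloride
Product: 3 (4S)-4-benzyl-3-(pent-4-enoyl)-1,3-oxazolidin-2-one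
Conditions: n-BuLi, THF, −78 °C; then 2, −78 → 0 °C
Reagents that add atoms: none
Why: N-acylation of the lithiated oxazolidinone loads the Evans auxiliary that will control both ring stereocentres of the cyclopentenol fragment; no stereocentre is formed.

Step 2
Reactants: 4 2-methylidenepropane-1,3-diol
Product: 5 2-({[tert-butyl(diphenyl)silyl]oxy}methyl)prop-2-en-1-ol
Conditions: NaH (1.0 equiv), THF, 0 °C; TBDPSCl, 23 °C
Reagents that add atoms: tert-butyl(chloro)diphenylsilane, CC(C)(C)[Si](Cl)(c1ccccc1)c1ccccc1
Why: O-silylation of the mono-sodium alkoxide of a symmetrical diol should stop at the mono-ether because only one equivalent of alkoxide is formed.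

Step 3
Reactants: 5 mono-silyl ether
Product: 6 2-({[tert-butyl(diphenyl)silyl]oxy}methyl)prop-2-enal
Conditions: Dess–Martin periodinane, NaHCO3, CH2Cl2, 0 → 23 °C
Reagents that add atoms: none
Why: Dess–Martin oxidation of a primary allylic alcohol gives the 2-substituted acrolein without over-oxidation or alkene migration.

Step 4
Reactants: 3 N-pentenoyl oxazolidinone; 6 enal
Product: 7 Evans syn-aldol adduct
Conditions: Bu2BOTf, iPr2NEt, CH2Cl2, −78 → 0 °C; 6, −78 → 0 °C; pH 7 buffer, MeOH, 30% H2O2
Reagents that add atoms: none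
Why: Evans syn-aldol reaction: the Z-boron enolate adds through a Zimmerman–Traxler chair on the face away from the benzyl group, setting the α-carbon (S) and the carbinol carbon (S), the later cis O/C pair on the ring.

Step 5
Reactants: 7 aldol adduct
Product: 8 cis-2-hydroxycyclopent-3-enyl imide
Conditions: Grubbs II (3 mol%), CH2Cl2, 40 °C
Reagents that add atoms: none
Why: Ring-closing metathesis of the 1,1-disubstituted and the terminal alkene closes the cyclopentene with its trisubstituted alkene; the two stereocentres are untouched and become cis on the ring.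

Step 6
Reactants: 8 imide
Product: 9 Weinreb amide
Conditions: MeNHOMe·HCl, AlMe3, THF, 0 → 23 °C
Reagents that add atoms: N,O-dimethylhydroxylamine hydrochloride, CNOC.Cl
Why: Aluminium-amide transamidation cleaves the exocyclic imide carbonyl selectively (assisted by the β-hydroxyl) and releases the auxiliary without touching the α-stereocentre.

Step 7
Reactants: 9 Weinreb amide
Product: 10 cis β-hydroxy methyl ketone
Conditions: MeMgBr (3 equiv), THF, −20 → 0 °C; aq NH4Cl
Reagents that add atoms: methylmagnesium bromide, C[Mg]Br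
Why: Grignard addition to a Weinreb amide stops at the ketone because the chelated tetrahedral intermediate survives until work-up.

Step 8
Reactants: 10 hydroxy ketone
Product: 11 ethenyl(dimethyl)silyl ether
Conditions: ClSiMe2CH=CH2, imidazole, CH2Cl2, 0 °C
Reagents that add atoms: chloro(ethenyl)dimethylsilane, C=C[Si](C)(C)Cl
Why: Silylation of the secondary alcohol protects it against retro-aldol cleavage and installs the silicon tether for the later metathesis.

Step 9
Reactants: 11 silyloxy ketone
Product: 12 isopropenyl compound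
Conditions: Ph3PCH3Br, KOtBu, THF, −78 → 0 °C
Reagents that add atoms: methyltriphenylphosphonium bromide, C[P+](c1ccccc1)(c1ccccc1)c1ccccc1.[Br-]
Why: Wittig methylenation of the methyl ketone at low temperature should outrun enolisation, so the α-stereocentre keeps its configuration.

Step 10
Reactants: 12 vinylsilyl ether with isopropenyl group
Product: 13 cis-fused alkenyl oxasiline
Conditions: Schrock Mo alkylidene catalyst (8 mol%), benzene, 60 °C
Reagents that add atoms: none
Why: Silicon-tethered ring-closing metathesis between the vinylsilane and the isopropenyl group gives a six-membered oxasilacycle whose endocyclic trisubstituted alkene can only be Z.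

Step 11
Reactants: 13 cyclic alkenylsiloxane
Product: 15 Z-iodoalkene alcohol (1S,5R), via N-silylsuccinimide 14 (not isolated)
Conditions: NIS, MeCN/ClCH2CN (4:1), 0 °C; then K2CO3 (cat.), MeOH, 0 °C
Reagents that add atoms: N-iodosuccinimide, O=C1CCC(=O)N1I
Why: Iododesilylation (ipso substitution through a β-silyl cation) replaces C–Si by C–I with retention, and methanolysis of the O–Si bond frees the alcohol while the TBDPS ether survives.

Step 12
Reactants: 16 (R)-(+)-pulegone
Product: 18 methyl (2R)-2-methyl-5-(propan-2-ylidene)cyclopentane-1-carboxylate (C-1 epimers), via pulegone dibromide 17 (not isolated)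
Conditions: Br2, NaHCO3, Et2O, 0 °C; then NaOMe, MeOH, reflux
Reagents that add atoms: sodium methoxide, C[O-].[Na+]
Why: Favorskii ring contraction of the α,α'-dibromide gives the cyclopentane ester; the methyl-bearing stereocentre is not involved and stays (R).

Step 13
Reactants: 18 methyl pulegenate
Product: 19 methyl (2R)-2-methyl-5-oxocyclopentane-1-carboxylate (C-1 epimers and enol)
Conditions: O3, CH2Cl2/MeOH, −78 °C; Me2S
Reagents that add atoms: ozone, [O-][O+]=O
Why: Ozonolysis of the tetrasubstituted isopropylidene alkene unveils the ring ketone as a β-keto ester.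

Step 14
Reactants: 15 cyclopentenol; 19 methyl β-keto ester
Product: 20 cyclopent-2-enyl β-keto ester (C-1 epimers)
Conditions: DMAP (0.3 equiv), toluene, reflux, 4 Å MS
Reagents that add atoms: none
Why: DMAP-catalysed transesterification of a β-keto ester (through the acylketene) is driven by removal of methanol and proceeds with retention at the carbinol carbon.

Step 15
Reactants: 20 cyclopent-2-enyl β-keto ester
Product: 23 (2S,3R)-2-[(1S,4S)-2-({[tert-butyl(diphenyl)silyl]oxy}methyl)-4-[(1Z)-1-iodoprop-1-en-2-yl]cyclopent-2-en-1-yl]-3-methylcyclopentan-1-one, via β-keto acid 21 (not isolated), via enol 22 (not isolated)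
Conditions: LDA (2.2 equiv), THF, −78 → 60 °C; 1 M HCl, 0 °C; toluene, 70 °C
Reagents that add atoms: none
Why: Double deprotonation converts all C-1 epimers and the enol of 20 into one dianion, whose ketene-acetal unit undergoes a concerted [3,3] shift (ester-dianion Carroll rearrangement, the decarboxylative relative of the Ireland–Claisen reaction, precedented for cycloalk-2-enyl β-keto esters); this forms the ring–ring bond, breaks the allylic C–O bond and moves the alkene. No ring is closed, since the six-membered array exists only in the transition state. The new stereocentre on the cyclopentene is fixed by suprafacial 1,3-chirality transfer from the C–O stereocentre, so the bond forms on the face that carried the ester oxygen, which is the face of the iodopropenyl group; chair and boat transition states and both enolate faces give the same result there, because the quaternary centre in which they differ is erased afterwards. Acidification and warming expel CO2 from β-keto acid 21 to give enol 22, and ketonisation on the face opposite the neighbouring methyl group should place the new ring substituent cis to that methyl group (kinetic protonation, as in decarboxylative routes to cis-2,3-disubstituted cyclopentanones). The step needs site selectivity for the ring CH terminus over the carbinol carbon, secured by the pericyclic topology, and facial selectivity in the protonation, secured by the methyl group from pulegone; the tether atoms leave as CO2.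

Step 16
Reactants: 23 cyclopentanone
Product: 24 (4R,5S)-4-methyl-5-substituted cyclopent-2-en-1-one
Conditions: LDA (1.1 equiv), THF, −78 °C; PhS(Cl)=N-tBu, −78 °C
Reagents that add atoms: none
Why: Kinetic deprotonation occurs at the unhindered α-CH2, and sulfinimidoyl chloride dehydrogenation of the lithium enolate introduces the enone double bond on that side without touching the two ring stereocentres.

Step 17
Reactants: 24 silyl ether
Product: 25 allylic alcohol
Conditions: HF·pyridine, pyridine, THF, 0 → 23 °C
Reagents that add atoms: none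
Why: Fluoride-mediated cleavage of the primary silyl ether under buffered, non-basic conditions leaves the epimerisable cis-enone intact.

Step 18
Reactants: 25 allylic alcohol
Product: 28 exocyclic methylene compound, via sulfonylhydrazine 26 (not isolated), via allylic diazene 27 (not isolated)
Conditions: 2-nitrobenzenesulfonylhydrazide, PPh3, DEAD, N-methylmorpholine, −30 → 23 °C
Reagents that add atoms: none
Why: Myers reductive 1,3-transposition: Mitsunobu N-alkylation, loss of sulfinic acid and retro-ene extrusion of N2 from the allylic diazene deliver hydrogen to the ring carbon and move the alkene to the exocyclic position.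

Step 19
Reactants: 28 exocyclic alkene
Product: 29 1,2-diol
Conditions: OsO4 (2 mol%), NMO, citric acid, acetone/H2O, 0 °C
Reagents that add atoms: N-methylmorpholine N-oxide, C[N+]1([O-])CCOCC1; water, O
Why: Upjohn dihydroxylation should pick the electron-rich 1,1-disubstituted alkene over the enone and the iodoalkene and attack the face opposite the two cis ring substituents, which puts the tertiary OH trans to the enone ring and sets the quaternary centre (R).

Step 20
Reactants: 29 diol
Product: 30 primary acetate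
Conditions: Ac2O, pyridine, DMAP (cat.), CH2Cl2, 0 °C
Reagents that add atoms: acetic anhydride, CC(=O)OC(C)=O
Why: Acylation distinguishes the primary from the tertiary hydroxyl on steric grounds.

Step 21
Reactants: 31 2-methylbut-3-yn-2-ol
Product: 32 3-hydroperoxy-3-methylbut-1-yne
Conditions: 50% H2O2, H2SO4 (cat.), 0 °C
Reagents that add atoms: hydrogen peroxide, OO
Why: Acid-catalysed perhydrolysis (SN1) of a tertiary propargylic alcohol gives the tertiary hydroperoxide.

Step 22
Reactants: 32 hydroperoxide
Product: 33 2-methoxyprop-2-yl peroxyketal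
Conditions: 2-methoxypropene, PPTS (cat.), CH2Cl2, 0 °C
Reagents that add atoms: 2-methoxypropene, COC(C)=C
Why: Acid-catalysed addition of the hydroperoxide to the enol ether masks it as a peroxyketal that is stable to base and metal catalysts.

Step 23
Reactants: 33 peroxy alkyne
Product: 34 (E)-alkenylstannane
Conditions: Bu3SnH, PdCl2(PPh3)2 (2 mol%), THF, 0 °C
Reagents that add atoms: tributyltin hydride, CCCC[SnH](CCCC)CCCC
Why: Palladium-catalysed syn-hydrostannylation places tin on the terminal carbon, away from the quaternary centre, and gives the E-alkene.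

Step 24
Reactants: 30 Z-iodoalkene; 34 alkenylstannane
Product: 35 protected (2Z,4E)-dienyl peroxide
Conditions: Pd2(dba)3 (5 mol%), AsPh3, DMF, 25 °C, dark
Reagents that add atoms: none
Why: Stille coupling joins the two sp2 carbons with retention of both alkene geometries under neutral conditions that the peroxyketal, the acetate and the cis-enone should tolerate.

Step 25
Reactants: 35 peroxyketal
Product: 36 target hydroperoxide
Conditions: AcOH/THF/H2O (4:2:1), 23 °C
Reagents that add atoms: none
Why: Mild acid hydrolysis of the mixed peroxyketal releases the hydroperoxide without ionising the tertiary allylic C–O bond or epimerising the enone.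

**Compound list**

1 | (4S)-4-benzyl-1,3-oxazolidin-2-one | O=C1N[C@@H](Cc2ccccc2)CO1 | starting material
2 | pent-4-enoyl chloride | C=CCCC(Cl)=O | starting material
3 | (4S)-4-benzyl-3-(pent-4-enoyl)-1,3-oxazolidin-2-one | C=CCCC(=O)N1[C@@H](Cc2ccccc2)COC1=O | intermediate
4 | 2-methylidenepropane-1,3-diol | C=C(CO)CO | starting material
5 | 2-({[tert-butyl(diphenyl)silyl]oxy}methyl)prop-2-en-1-ol | C=C(CO)CO[Si](c1ccccc1)(c1ccccc1)C(C)(C)C | intermediate
6 | 2-({[tert-butyl(diphenyl)silyl]oxy}methyl)prop-2-enal | C=C(C=O)CO[Si](c1ccccc1)(c1ccccc1)C(C)(C)C | intermediate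
7 | (4S)-4-benzyl-3-[(2S)-2-[(1S)-2-({[tert-butyl(diphenyl)silyl]oxy}methyl)-1-hydroxyprop-2-en-1-yl]pent-4-enoyl]-1,3-oxazolidin-2-one | C=CC[C@@H]([C@H](O)C(=C)CO[Si](c1ccccc1)(c1ccccc1)C(C)(C)C)C(=O)N1[C@@H](Cc2ccccc2)COC1=O | intermediate
8 | (4S)-4-benzyl-3-{[(1S,2S)-3-({[tert-butyl(diphenyl)silyl]oxy}methyl)-2-hydroxycyclopent-3-en-1-yl]carbonyl}-1,3-oxazolidin-2-one (OH and acyl cis) | O[C@@H]1C(CO[Si](c2ccccc2)(c2ccccc2)C(C)(C)C)=CC[C@@H]1C(=O)N1[C@@H](Cc2ccccc2)COC1=O | intermediate
9 | (1S,2S)-3-({[tert-butyl(diphenyl)silyl]oxy}methyl)-2-hydroxy-N-methoxy-N-methylcyclopent-3-ene-1-carboxamide | O[C@@H]1C(CO[Si](c2ccccc2)(c2ccccc2)C(C)(C)C)=CC[C@@H]1C(=O)N(C)OC | intermediate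
10 | 1-[(1S,2S)-3-({[tert-butyl(diphenyl)silyl]oxy}methyl)-2-hydroxycyclopent-3-en-1-yl]ethan-1-one | O[C@@H]1C(CO[Si](c2ccccc2)(c2ccccc2)C(C)(C)C)=CC[C@@H]1C(C)=O | intermediate
11 | 1-[(1S,2S)-3-({[tert-butyl(diphenyl)silyl]oxy}methyl)-2-{[ethenyl(dimethyl)silyl]oxy}cyclopent-3-en-1-yl]ethan-1-one | C=C[Si](C)(C)O[C@@H]1C(CO[Si](c2ccccc2)(c2ccccc2)C(C)(C)C)=CC[C@@H]1C(C)=O | intermediate
12 | {[(1S,5R)-2-({[tert-butyl(diphenyl)silyl]oxy}methyl)-5-(prop-1-en-2-yl)cyclopent-2-en-1-yl]oxy}(ethenyl)dimethylsilane | C=C[Si](C)(C)O[C@@H]1C(CO[Si](c2ccccc2)(c2ccccc2)C(C)(C)C)=CC[C@@H]1C(C)=C | intermediate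
13 | (4aR,7aS)-7-({[tert-butyl(diphenyl)silyl]oxy}methyl)-2,2,4-trimethyl-2,4a,5,7a-tetrahydrocyclopenta[e][1,2]oxasiline (cis-fused) | CC1=C[Si](C)(C)O[C@@H]2C(CO[Si](c3ccccc3)(c3ccccc3)C(C)(C)C)=CC[C@H]12 | intermediate
14 | 1-[({(1S,5R)-2-({[tert-butyl(diphenyl)silyl]oxy}methyl)-5-[(1Z)-1-iodoprop-1-en-2-yl]cyclopent-2-en-1-yl}oxy)dimethylsilyl]pyrrolidine-2,5-dione | O=C1CCC(=O)N1[Si](C)(C)O[C@@H]1C(CO[Si](c2ccccc2)(c2ccccc2)C(C)(C)C)=CC[C@@H]1/C(C)=C\I | intermediate
15 | (1S,5R)-2-({[tert-butyl(diphenyl)silyl]oxy}methyl)-5-[(1Z)-1-iodoprop-1-en-2-yl]cyclopent-2-en-1-ol | O[C@@H]1C(CO[Si](c2ccccc2)(c2ccccc2)C(C)(C)C)=CC[C@@H]1/C(C)=C\I | intermediate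
16 | (R)-(+)-pulegone, (5R)-5-methyl-2-(propan-2-ylidene)cyclohexan-1-one | C[C@@H]1CCC(=C(C)C)C(=O)C1 | starting material
17 | (5R)-2-bromo-2-(2-bromopropan-2-yl)-5-methylcyclohexan-1-one (C-2 epimers) | C[C@@H]1CCC(Br)(C(C)(C)Br)C(=O)C1 | intermediate
18 | methyl (2R)-2-methyl-5-(propan-2-ylidene)cyclopentane-1-carboxylate (C-1 epimers) | COC(=O)C1C(=C(C)C)CC[C@H]1C | intermediate
19 | methyl (2R)-2-methyl-5-oxocyclopentane-1-carboxylate (C-1 epimers and enol) | COC(=O)C1C(=O)CC[C@H]1C | intermediate
20 | (1S,5R)-2-({[tert-butyl(diphenyl)silyl]oxy}methyl)-5-[(1Z)-1-iodoprop-1-en-2-yl]cyclopent-2-en-1-yl (2R)-2-methyl-5-oxocyclopentane-1-carboxylate (C-1 epimers) | O=C(O[C@@H]1C(CO[Si](c2ccccc2)(c2ccccc2)C(C)(C)C)=CC[C@@H]1/C(C)=C\I)C1C(=O)CC[C@H]1C | intermediate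
21 | (2R)-2-methyl-5-oxocyclopentane-1-carboxylic acid bearing at C-1 the cyclopent-2-en-1-yl group of 23 (quaternary C-1 unassigned; other centres as in 23) | OC(=O)C1([C@@H]2C[C@H](/C(C)=C\I)C=C2CO[Si](c2ccccc2)(c2ccccc2)C(C)(C)C)C(=O)CC[C@H]1C | intermediate
22 | (3R)-3-methylcyclopent-1-en-1-ol bearing at C-2 the cyclopent-2-en-1-yl group of 23 (centres as in 23) | OC1=C([C@@H]2C[C@H](/C(C)=C\I)C=C2CO[Si](c2ccccc2)(c2ccccc2)C(C)(C)C)[C@H](C)CC1 | intermediate
23 | (2S,3R)-2-[(1S,4S)-2-({[tert-butyl(diphenyl)silyl]oxy}methyl)-4-[(1Z)-1-iodoprop-1-en-2-yl]cyclopent-2-en-1-yl]-3-methylcyclopentan-1-one | CC(C)(C)[Si](OCC1=C[C@@H](/C(C)=C\I)C[C@H]1[C@H]1C(=O)CC[C@H]1C)(c1ccccc1)c1ccccc1 | intermediate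
24 | (4R,5S)-5-[(1S,4S)-2-({[tert-butyl(diphenyl)silyl]oxy}methyl)-4-[(1Z)-1-iodoprop-1-en-2-yl]cyclopent-2-en-1-yl]-4-methylcyclopent-2-en-1-one | CC(C)(C)[Si](OCC1=C[C@@H](/C(C)=C\I)C[C@H]1[C@H]1C(=O)C=C[C@H]1C)(c1ccccc1)c1ccccc1 | intermediate
25 | (4R,5S)-5-[(1S,4S)-2-(hydroxymethyl)-4-[(1Z)-1-iodoprop-1-en-2-yl]cyclopent-2-en-1-yl]-4-methylcyclopent-2-en-1-one | OCC1=C[C@@H](/C(C)=C\I)C[C@H]1[C@H]1C(=O)C=C[C@H]1C | intermediate
26 | N-alkyl-N-(2-nitrobenzenesulfonyl)hydrazine formed at the CH2OH carbon of 25 (centres as in 25) | NN(CC1=C[C@@H](/C(C)=C\I)C[C@H]1[C@H]1C(=O)C=C[C@H]1C)S(=O)(=O)c1ccccc1[N+](=O)[O-] | intermediate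
27 | monoalkyl diazene (CH2–N=NH) derived from 26 (centres as in 25) | N=NCC1=C[C@@H](/C(C)=C\I)C[C@H]1[C@H]1C(=O)C=C[C@H]1C | intermediate
28 | (4R,5S)-5-[(1S,4S)-4-[(1Z)-1-iodoprop-1-en-2-yl]-2-methylidenecyclopentyl]-4-methylcyclopent-2-en-1-one | C=C1C[C@@H](/C(C)=C\I)C[C@H]1[C@H]1C(=O)C=C[C@H]1C | intermediate
29 | (4R,5S)-5-[(1S,2R,4S)-2-hydroxy-2-(hydroxymethyl)-4-[(1Z)-1-iodoprop-1-en-2-yl]cyclopentyl]-4-methylcyclopent-2-en-1-one | OC[C@@]1(O)C[C@@H](/C(C)=C\I)C[C@H]1[C@H]1C(=O)C=C[C@H]1C | intermediate
30 | [(1R,2S,4S)-1-hydroxy-4-[(1Z)-1-iodoprop-1-en-2-yl]-2-[(1S,5R)-5-methyl-2-oxocyclopent-3-en-1-yl]cyclopentyl]methyl acetate | CC(=O)OC[C@@]1(O)C[C@@H](/C(C)=C\I)C[C@H]1[C@H]1C(=O)C=C[C@H]1C | intermediate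
31 | 2-methylbut-3-yn-2-ol | CC(C)(O)C#C | starting material
32 | 3-hydroperoxy-3-methylbut-1-yne | CC(C)(OO)C#C | intermediate
33 | 3-[(2-methoxypropan-2-yl)peroxy]-3-methylbut-1-yne | COC(C)(C)OOC(C)(C)C#C | intermediate
34 | tributyl[(1E)-3-[(2-methoxypropan-2-yl)peroxy]-3-methylbut-1-en-1-yl]stannane | CCCC[Sn](CCCC)(CCCC)/C=C/C(C)(C)OOC(C)(C)OC | intermediate
35 | [(1R,2S,4S)-1-hydroxy-4-[(2Z,4E)-6-[(2-methoxypropan-2-yl)peroxy]-6-methylhepta-2,4-dien-2-yl]-2-[(1S,5R)-5-methyl-2-oxocyclopent-3-en-1-yl]cyclopentyl]methyl acetate | CC(=O)OC[C@@]1(O)C[C@@H](/C(C)=C\C=C\C(C)(C)OOC(C)(C)OC)C[C@H]1[C@H]1C(=O)C=C[C@H]1C | intermediate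
36 | [(1R,2S,4S)-1-hydroxy-4-[(2Z,4E)-6-hydroperoxy-6-methylhepta-2,4-dien-2-yl]-2-[(1S,5R)-5-methyl-2-oxocyclopent-3-en-1-yl]cyclopentyl]methyl acetate (CNP0204569.1) | CC(=O)OC[C@@]1(O)C[C@@H](/C(C)=C\C=C\C(C)(C)OO)C[C@H]1[C@H]1C(=O)C=C[C@H]1C | target

**Step count and risks**

Total step count: 25. Longest linear sequence: 19 steps (steps 2–11, 14–20, 24, 25).

Step 15 (most likely to fail). The [3,3] shift joins two hindered carbons, and the ketonisation of enol 22 may show poor facial selectivity, or the cis ketone may epimerise on work-up, so that the trans isomer accompanies 23. Fallback (the ring-junction centre is set by a separate kinetic protonation of a dienolate instead of by the ketonisation): setting out again from 20, the rearrangement is run as before and the mixture of 23 with the trans ketone F1 is not separated. It is dehydrogenated as in step 16 to 24 together with the trans enone F2. LDA (THF, −78 °C) removes the only α'-hydrogen of both epimers to give one cross-conjugated lithium dienolate F3, which is quenched at −78 °C with 2,6-di-tert-butylphenol on the face opposite the methyl group. The route is rejoined at 24.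

Step 24. Pd(0) may insert into the O–O bond of the peroxyketal (reductive loss of the peroxide) before or after the coupling, or the hindered Z-iodoalkene may couple slowly and lose geometry. Fallback (the peroxide never meets palladium; the E-alkene is made by cross-metathesis): 30 is coupled with tributyl(vinyl)stannane (Pd2(dba)3, AsPh3) to the terminal diene F4. Separately, 2-methylbut-3-en-2-ol is perhydrolysed (50% H2O2, cat. H2SO4) to 2-hydroperoxy-2-methylbut-3-ene F5, which is capped with 2-methoxypropene (PPTS) to the peroxyketal alkene F6. Cross-metathesis of F4 with excess F6 (Hoveyda–Grubbs II, CH2Cl2, 40 °C) should give the E-alkene, because the quaternary allylic olefin cannot homodimerise and the trisubstituted alkene is inert. The route is rejoined at 35.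

Step 19. Osmylation may also attack the iodoalkene or the enone, or show low facial selectivity at the exocyclic alkene. Fallback (epoxidation and SN2 opening replace osmylation and acylation): 28 is epoxidised with buffered mCPBA (NaHCO3, CH2Cl2, 0 °C) from the less hindered face to the spiro-epoxide F7. Its CH2 terminus is opened with tetrabutylammonium acetate in acetic acid to give the tertiary alcohol and the primary acetate directly. The route is rejoined at 30, bypassing 29.

Further compounds
F1 | step 15 | trans ketone, (2R,3R)-epimer of 23 | CC(C)(C)[Si](OCC1=C[C@@H](/C(C)=C\I)C[C@H]1[C@@H]1C(=O)CC[C@H]1C)(c1ccccc1)c1ccccc1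
F2 | step 15 | trans enone, (4R,5R)-epimer of 24 | CC(C)(C)[Si](OCC1=C[C@@H](/C(C)=C\I)C[C@H]1[C@@H]1C(=O)C=C[C@H]1C)(c1ccccc1)c1ccccc1
F3 | step 15 | lithium cross-conjugated dienolate of 24 | [Li+].[O-]C1=C([C@@H]2C[C@H](/C(C)=C\I)C=C2CO[Si](c2ccccc2)(c2ccccc2)C(C)(C)C)[C@H](C)C=C1
F4 | step 24 | [(1R,2S,4S)-1-hydroxy-4-[(2Z)-penta-2,4-dien-2-yl]-2-[(1S,5R)-5-methyl-2-oxocyclopent-3-en-1-yl]cyclopentyl]methyl acetate | CC(=O)OC[C@@]1(O)C[C@@H](/C(C)=C\C=C)C[C@H]1[C@H]1C(=O)C=C[C@H]1C
F5 | step 24 | 2-hydroperoxy-2-methylbut-3-ene | C=CC(C)(C)OO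
F6 | step 24 | 3-[(2-methoxypropan-2-yl)peroxy]-3-methylbut-1-ene | COC(C)(C)OOC(C)(C)C=C
F7 | step 19 | spiro-epoxide of 28 (oxirane oxygen trans to the enone ring) | C1O[C@@]12C[C@@H](/C(C)=C\I)C[C@H]2[C@H]1C(=O)C=C[C@H]1C
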